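(Readings and results stem from a simulated flask with made-up constants; noise was put on by code.)

The noon and dawn runs held one thing still: the capture agent rose from 0.013 M to 0.019 M, yet target stood at 48.5% and 48.5% at 20.0 h, so I took their curve as the one to read for this flask at 0.0250 M.

| setting | noon | dawn | flask |
|---|---|---|---|
| substrate | 0.25 M (fed, over 20 h) | 0.25 M (fed, over 20 h) | 0.25 M (fed, over 20 h) |
| partner | 0.75 M | 0.75 M | 0.750 M |
| capture agent | 0.013 M | 0.019 M | 0.0250 M |
| remark | run made earlier; the fed solution adds 1.0 times the starting volume | run made earlier; the fed solution adds 1.0 times the starting volume | the fed solution adds 1.0 times the starting volume |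
| time |  |  | 30 h |

- noon (time / h: target / %): 1.33: 1.5; 4.00: 3.3; 6.00: 7.7; 10.0: 18.6; 15.0: 32.0; 20.0: 48.5; 25.0: 59.6
- dawn (time / h: target / %): 1.33: 0.5; 4.00: 4.2; 6.00: 7.7; 10.0: 18.4; 15.0: 32.0; 20.0: 48.5; 25.0: 59.2

(standard deviation of a reading: 0.5 percentage points)

* amount of target in percent of the substrate charged, at 3.0 h, 10 h and 30 h

- every charge counts on the volume at the start, and the solution that is fed holds the whole dose
- steps under discussion: substrate -> target; partner + open intermediate -> side product A; partner + open intermediate -> side product B; capture agent + open intermediate -> trapped intermediate; substrate + partner -> open intermediate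
- percentages count the whole charge, also what has not yet gone in

Next I froze a quantity. Between 10.0 h and 20.0 h the noon run gained 30 percentage points of target while the feed delivered 50.0% of the charge. That gave the target share of the dose, the target gained per substrate dosed (a selectivity), of 0.598. Applied to the dawn run from its 10.0 h reading, this share gave 48.3% at 20.0 h, and that run read 48.5%.

I then reached the 30 h value in two ways. Frozen to the end, the share gave 59.8% of the charge. For the second way, the straight noon line met zero target at a lag of 3.78 h, which I read as the substrate's lifetime and held fixed, as an assumption of my reckoning. Shrinking the noon gain of the last 5.00 h by that lifetime and adding it to 59.6% gave 62.6%, more than the frozen share.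

The two parted, and the frozen share was the one that cheated. Noon already read 59.6% at 25.0 h, after a gain of 11 points in the 5.00 h since the feed ended, and its share read 0.536 and then a higher 0.660 across the two halves of that stretch. So I committed to 62.6% for this flask at 30 h.

The forecast gave 2.5%, 18.5% and 63.5%, and at 30 h that is higher than my figure. Its view of the flask was this: “Target therefore comes directly from substrate, and the trap only removes the open intermediate downstream.”

The flask gave 2.37%, 17.7% and 63.6%, so the forecast held, under these equations:

    substrate → target (k = 0.00220 min⁻¹)
    partner + open intermediate → side product A (k = 1.24 × 10⁻⁴ M⁻¹ min⁻¹)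
    partner + open intermediate → side product B (k = 3.74 × 10⁻⁴ M⁻¹ min⁻¹)
    capture agent + open intermediate → trapped intermediate (k = 0.00135 M⁻¹ min⁻¹)
    substrate + partner → open intermediate (k = 0.00261 M⁻¹ min⁻¹)

At 30.0 h this flask held 0.517% of trapped intermediate, and the capture step made no difference to the target. Carried forward from this flask's 10 h value, the share gave 32.6% at 15.0 h, where the flask stood at 32.2%.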